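Ring B is closed last, on a finished ring C, by joining C6 to C5 (pimarane numbering). The key step is a palladium/light radical cyclisation–carbonylation: the α-iodo ketone at C7/C6 gives the C6 radical, which adds 6-exo to C5 of an isobutenyl group on C10; the tertiary C4 radical then captures CO. One operation thus forms ring B, the C5 stereocentre and the quaternary C4–C3O2H unit. It exploits the 1,5-relationship of the C7 oxygen and the C3 carboxyl across C6–C5–C4 in ring B and the cleaved ring A, with C5=C4Me2 as latent 2-methylpropanoic acid. The precursor is a ring C ketone with an iodoacetyl group on C8 and the quaternary C10 on C9.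

Key step: step 18

Remark on numbering and faces: carbons carry pimarane numbers. Ring C = C8, C9, C11, C12, C13, C14; C13 carries methyl and vinyl; C14 is the ring ketone; C8 the tertiary carbinol; C11 the benzoate carbon. C10 carries C20 (methyl), C1H2–C2O2H and C5; C5 carries C4Me2–C3O2H; C6 is the ring B CH2; C7 the acetate carbon. α is the face of ring C that carries the C13 vinyl group, β the face of the C13 methyl group.

Assumption: the D-fructose-derived Shi ketone is taken to deliver the 6R alcohol in step 2; if the facial sense proves opposite, the enantiomeric ketone is used.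

Step 1
Reactants: 1 3-ethoxycyclohex-2-en-1-one
Product: 2 [(5-ethoxycyclohexa-1,5-dien-1-yl)oxy]triethylsilane
Conditions: LiN(iPr)2, THF, −78 °C; Et3SiCl, −78 → 0 °C
Reagents that add atoms: chlorotriethylsilane CC[Si](Cl)(CC)CC
Why: Kinetic deprotonation of the vinylogous ester at the α' carbon and O-silylation should give the cross-conjugated silyl dienol ether (silyl enol ether formation); no stereocenter is formed.

Step 2
Reactants: 2 [(5-ethoxycyclohexa-1,5-dien-1-yl)oxy]triethylsilane
Product: 4 (6R)-3-ethoxy-6-hydroxycyclohex-2-en-1-one, via silyloxy epoxide 3 (not isolated)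
Conditions: Shi ketone (D-fructose-derived, 30 mol%), KHSO5 (as Oxone), K2CO3, Na2B4O7 buffer, Bu4NHSO4 (cat.), MeCN/CH2(OMe)2/H2O, 0 °C; then citric acid, MeOH
Reagents that add atoms: potassium peroxymonosulfate [K+].[O-]S(=O)(=O)OO
Why: Shi asymmetric epoxidation of the silyl enol ether double bond (a catalytic asymmetric Rubottom oxidation) should give the epoxide, which collapses on acidic methanolysis to the α'-hydroxy ketone; the chiral dioxirane sets this carbinol center (the future C14).

Step 3
Reactants: 4 (6R)-3-ethoxy-6-hydroxycyclohex-2-en-1-one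
Product: 5 (6R)-6-[(tert-butyldimethylsilyl)oxy]-3-ethoxycyclohex-2-en-1-one
Conditions: t-BuMe2SiCl, imidazole, DMF, rt
Reagents that add atoms: tert-butyldimethylsilyl chloride CC(C)(C)[Si](C)(C)Cl
Why: Standard silylation of the secondary alcohol; the stereocenter is untouched.

Step 4
Reactants: 5 (6R)-6-[(tert-butyldimethylsilyl)oxy]-3-ethoxycyclohex-2-en-1-one
Product: 7 (4R)-4-[(tert-butyldimethylsilyl)oxy]-3-ethenylcyclohex-2-en-1-one, via tertiary allylic alcohol 6 (not isolated)
Conditions: CH2=CHMgBr, THF, −78 → 0 °C; then 1 M HCl, 0 °C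
Reagents that add atoms: vinylmagnesium bromide C=C[Mg]Br; water O
Why: Stork–Danheiser sequence: 1,2-addition of the Grignard reagent to the vinylogous ester carbonyl, then acid hydrolysis of the enol ether and loss of water transpose the enone and place the vinyl group on the future C13.

Step 5
Reactants: 7 (4R)-4-[(tert-butyldimethylsilyl)oxy]-3-ethenylcyclohex-2-en-1-one
Product: 8 (3R,4R)-4-[(tert-butyldimethylsilyl)oxy]-3-ethenyl-3-methylcyclohexan-1-one
Conditions: Me3Al, Cu(O2CC4H3S) (copper thiophene-2-carboxylate, 5 mol%), phosphoramidite ligand (10 mol%), Et2O, −30 °C; aq. KNaC4H4O6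
Reagents that add atoms: trimethylaluminium C[Al](C)C
Why: Copper-catalysed conjugate addition of trimethylaluminium, which on 3-alkenylcyclohexenones goes 1,4 and not 1,6, should build the quaternary C13; methyl enters anti to the adjacent silyloxy group, so methyl is β and the vinyl group is cis (α) to the C14 oxygen.

Step 6
Reactants: 8 (3R,4R)-4-[(tert-butyldimethylsilyl)oxy]-3-ethenyl-3-methylcyclohexan-1-one
Product: 9 tert-butyl{[(1R,2R)-2-ethenyl-4,4-dimethoxy-2-methylcyclohexyl]oxy}dimethylsilane
Conditions: HC(OMe)3, MeOH, pyridinium p-toluenesulfonate (cat.), rt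
Reagents that add atoms: trimethyl orthoformate COC(OC)OC
Why: Acid-catalysed ketalisation with the orthoformate as water scavenger prepares the C11 ketone for enol ether exchange.

Step 7
Reactants: 10 4-methyl-5,6-dihydro-2H-pyran-2-one
Product: 11 (3Z)-3,5-dimethylhex-3-ene-1,5-diol
Conditions: MeLi (3.5 equiv), CeCl3, THF, −78 → 0 °C; aq. NH4Cl
Reagents that add atoms: methyllithium [Li]C
Why: Double 1,2-addition of the methyl nucleophile to the unsaturated lactone carbonyl opens the ring to the tertiary allylic alcohol and keeps the Z geometry that the ring enforced.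

Step 8
Reactants: 11 (3Z)-3,5-dimethylhex-3-ene-1,5-diol
Product: 12 (3Z)-6-[(tert-butyldimethylsilyl)oxy]-2,4-dimethylhex-3-en-2-ol
Conditions: t-BuMe2SiCl (1.05 equiv), imidazole, CH2Cl2, 0 °C
Reagents that add atoms: tert-butyldimethylsilyl chloride CC(C)(C)[Si](C)(C)Cl
Why: Selective silylation of the primary hydroxyl in the presence of the hindered tertiary one.

Step 9
Reactants: 9 tert-butyl{[(1R,2R)-2-ethenyl-4,4-dimethoxy-2-methylcyclohexyl]oxy}dimethylsilane; 12 (3Z)-6-[(tert-butyldimethylsilyl)oxy]-2,4-dimethylhex-3-en-2-ol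
Product: 14 Claisen ketone (C11 ketone; 9α-H; 9β-C10 side chain; 13β-methyl; 13α-ethenyl; 14α-OSiMe2t-Bu), via allyl enol ether 13 (not isolated)
Conditions: 12 (1.5 equiv), EtCO2H (10 mol%), xylene, 140 °C, MeOH distilled off
Reagents that add atoms: none
Why: Ketal exchange and loss of methanol should give the C9=C11 allyl enol ether, whose Claisen rearrangement through a chair transition state on the β face of C9 (the α face is blocked by the 1,3-syn-axial 14α-silyloxy group) turns the Z alkene geometry into the C10 configuration and sets C9 (H α).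

Step 10
Reactants: 14 Claisen ketone
Product: 15 11α-alcohol (equatorial hydroxyl; other groups as in 14)
Conditions: Li, NH3 (l), THF, t-BuOH, −78 °C; NH4Cl
Reagents that add atoms: none
Why: Dissolving-metal reduction should give the thermodynamically preferred equatorial 11α alcohol (the 11β epimer would be 1,3-diaxial to the axial 13β methyl); isolated alkenes and silyl ethers are inert, and the ketone is consumed before C9 can enolise.

Step 11
Reactants: 15 11α-alcohol
Product: 16 11α-benzoate
Conditions: PhCOCl, pyridine, 4-(dimethylamino)pyridine (cat.), CH2Cl2, 0 °C → rt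
Reagents that add atoms: benzoyl chloride O=C(Cl)c1ccccc1
Why: Nucleophile-catalysed acylation of the equatorial secondary alcohol installs the benzoate of the target with retention.

Step 12
Reactants: 16 11α-benzoate
Product: 17 diol (free 14α-hydroxyl and free primary C2 hydroxyl)
Conditions: aq. HF (48%), MeCN, rt
Reagents that add atoms: none
Why: Fluoride-driven cleavage of both silyl ethers frees the C14 and C2 hydroxyls; benzoate and alkenes are stable.

Step 13
Reactants: 17 diol
Product: 18 keto acid (C14 ketone; C2 carboxylic acid)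
Conditions: CrO3, H2SO4, H2O, acetone, 0 °C
Reagents that add atoms: water O
Why: Jones oxidation takes the secondary C14 alcohol to the ketone and the primary C2 alcohol through the aldehyde hydrate to the carboxylic acid in one operation.

Step 14
Reactants: 18 keto acid
Product: 20 C8 triethylsilyloxy ketone acid, via C8 hydroxy ketone 19 (not isolated)
Conditions: KN(SiMe3)2 (2.2 equiv), THF, −78 °C; 2-(phenylsulfonyl)-3-phenyloxaziridine; then Et3SiCl; aq. NaH2PO4
Reagents that add atoms: 2-(phenylsulfonyl)-3-phenyloxaziridine O=S(=O)(c1ccccc1)N1OC1c1ccccc1; chlorotriethylsilane CC[Si](Cl)(CC)CC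
Why: The C14 ketone can enolise only towards C8 (C13 is quaternary), and Davis oxidation of the potassium enolate followed by in-flask silylation should give the α-silyloxy ketone; the C8 configuration formed here (oxygen expected on the less hindered α face) is erased in step 15.

Step 15
Reactants: 20 C8 triethylsilyloxy ketone acid
Product: 21 aldol adduct (C8 quaternary: 8β-OSiEt3 and 8α-(1-hydroxyethyl); both carbinol epimers)
Conditions: LiN(iPr)2 (2.3 equiv), THF, −78 °C; CH3CHO; aq. NH4Cl then NaH2PO4
Reagents that add atoms: acetaldehyde CC=O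
Why: Aldol addition of the tetrasubstituted α-silyloxy enolate to acetaldehyde should form the C8–C7 bond on the α face, anti to the axial 13β methyl and to the C9 substituent, leaving the C8 oxygen β (axial) and C7 α (equatorial) as in the target.

Step 16
Reactants: 21 aldol adduct
Product: 22 methyl ketone (8α-acetyl; 8β-OSiEt3)
Conditions: Dess–Martin periodinane, NaHCO3, CH2Cl2, rt
Reagents that add atoms: none
Why: Dess–Martin oxidation of the secondary carbinol gives the C7 ketone; the tertiary silyl ether and the carboxylic acid are inert.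

Step 17
Reactants: 22 methyl ketone
Product: 23 iodo ketone (8α-iodoacetyl; 8β-OSiEt3)
Conditions: LiN(SiMe3)2 (2.2 equiv), THF, −78 °C; N-iodosuccinimide; aq. NaH2PO4
Reagents that add atoms: N-iodosuccinimide O=C1CCC(=O)N1I
Why: The methyl ketone has a single enolisable position (C6), so enolate iodination should give the α-iodo ketone regiospecifically.

Step 18
Reactants: 23 iodo ketone
Product: 24 tricyclic keto diacid (trans-fused rings B/C; 5α-H; C7 ketone; 8β-OSiEt3; C2 and C3 carboxylic acids)
Conditions: CO (45 atm), Pd(PPh3)4 (5 mol%), hν (xenon lamp, Pyrex), K2CO3, H2O, C6H6, rt; then aq. HCl to pH 3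
Reagents that add atoms: carbon monoxide [C-]#[O+]; water O
Why: Light and the palladium catalyst cleave the C6–I bond to the electrophilic C6 α-keto radical, which adds 6-exo-trig to C5 of the electron-rich C5=C4Me2 alkene to close ring B; the resulting nucleophilic tertiary C4 radical captures CO and the acyl radical is taken up as an acylpalladium iodide that water cleaves to the C3 acid. The closest known reaction type is the palladium/light atom-transfer carbonylation of alkyl iodides, including its cascade form in which an α-iodo carbonyl compound, an alkene, CO and a protic nucleophile are joined, together with iodine-atom-transfer cyclisation of α-iodo ketones. Ring B closes through a chair transition state whose shape is fixed by the trans-diequatorial C8–C7 and C9–C10 bonds on ring C, so the B/C fusion is trans. The new C5 stereocenter is set by the CMe2 terminus taking the equatorial position of that chair, which places H-5 axial (α) and anti to the axial C20 methyl. The step needs attack on the trisubstituted alkene rather than on the C13 vinyl group and CO capture by the tertiary radical rather than elimination or reduction; the polarity match of the radical with the more electron-rich alkene, the favourable six-membered chair and the high CO pressure should secure both.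

Step 19
Reactants: 24 tricyclic keto diacid
Product: 25 8β-hydroxy-7-keto diacid
Conditions: HF·pyridine, THF, 0 °C → rt
Reagents that add atoms: none
Why: Fluoride cleavage of the tertiary triethylsilyl ether frees the C8 hydroxyl that directs the next step.

Step 20
Reactants: 25 8β-hydroxy-7-keto diacid
Product: 26 7α,8β-diol diacid
Conditions: NaBH(OAc)3, AcOH, MeCN, 0 °C → rt
Reagents that add atoms: none
Why: Hydroxyl-directed reduction (Saksena–Evans type): the acetoxyborohydride bound to the C8 oxygen delivers hydride to the β face of the C7 ketone, giving the axial 7α alcohol trans to the 8β hydroxyl; the C14 ketone, flanked by two quaternary carbons, should be left.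

Step 21
Reactants: 26 7α,8β-diol diacid
Product: 27 CNP0315860.1 (target)
Conditions: Ac2O, pyridine, 4-(dimethylamino)pyridine (cat.), CH2Cl2, rt; then H2O/THF, NaHCO3; acidify to pH 3
Reagents that add atoms: acetic anhydride CC(=O)OC(C)=O
Why: Nucleophile-catalysed acetylation of the only secondary alcohol; the tertiary C8 hydroxyl does not react and any mixed anhydrides of the two acids are hydrolysed in the aqueous work-up.

Compound list

1 | 3-ethoxycyclohex-2-en-1-one | CCOC1=CC(=O)CCC1 | starting material
2 | [(5-ethoxycyclohexa-1,5-dien-1-yl)oxy]triethylsilane | CCOC1=CC(O[Si](CC)(CC)CC)=CCC1 | intermediate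
3 | 3-ethoxy-1-[(triethylsilyl)oxy]-7-oxabicyclo[4.1.0]hept-2-ene (epoxide oxygen on the face that becomes the 6R hydroxyl) | CCOC1=C[C@]2(O[Si](CC)(CC)CC)O[C@@H]2CC1 | intermediate
4 | (6R)-3-ethoxy-6-hydroxycyclohex-2-en-1-one | CCOC1=CC(=O)[C@H](O)CC1 | intermediate
5 | (6R)-6-[(tert-butyldimethylsilyl)oxy]-3-ethoxycyclohex-2-en-1-one | CCOC1=CC(=O)[C@H](O[Si](C)(C)C(C)(C)C)CC1 | intermediate
6 | (6R)-6-[(tert-butyldimethylsilyl)oxy]-3-ethoxy-1-ethenylcyclohex-2-en-1-ol (both C1 epimers) | CCOC1=CC(O)(C=C)[C@H](O[Si](C)(C)C(C)(C)C)CC1 | intermediate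
7 | (4R)-4-[(tert-butyldimethylsilyl)oxy]-3-ethenylcyclohex-2-en-1-one | C=CC1=CC(=O)CC[C@H]1O[Si](C)(C)C(C)(C)C | intermediate
8 | (3R,4R)-4-[(tert-butyldimethylsilyl)oxy]-3-ethenyl-3-methylcyclohexan-1-one | C=C[C@@]1(C)CC(=O)CC[C@H]1O[Si](C)(C)C(C)(C)C | intermediate
9 | tert-butyl{[(1R,2R)-2-ethenyl-4,4-dimethoxy-2-methylcyclohexyl]oxy}dimethylsilane | C=C[C@@]1(C)CC(OC)(OC)CC[C@H]1O[Si](C)(C)C(C)(C)C | intermediate
10 | 4-methyl-5,6-dihydro-2H-pyran-2-one | CC1=CC(=O)OCC1 | starting material
11 | (3Z)-3,5-dimethylhex-3-ene-1,5-diol | OCC/C(C)=C\C(C)(C)O | intermediate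
12 | (3Z)-6-[(tert-butyldimethylsilyl)oxy]-2,4-dimethylhex-3-en-2-ol | CC(C)(O)/C=C(/C)CCO[Si](C)(C)C(C)(C)C | intermediate
13 | allyl enol ether: C9=C11 enol ether of ketone 8 with the tertiary oxygen of 12 (Z alkene kept) | C=C[C@@]1(C)CC(OC(C)(C)/C=C(/C)CCO[Si](C)(C)C(C)(C)C)=CC[C@H]1O[Si](C)(C)C(C)(C)C | intermediate
14 | Claisen ketone: cyclohexanone (C11=O) with 9α-H; 9β-C10 [C10 carries methyl, 2-(tert-butyldimethylsilyloxy)ethyl and 2-methylprop-1-enyl, configuration as in the target]; 13β-methyl; 13α-ethenyl; 14α-OSiMe2t-Bu | C=C[C@@]1(C)CC(=O)[C@H]([C@@](C)(CCO[Si](C)(C)C(C)(C)C)C=C(C)C)C[C@H]1O[Si](C)(C)C(C)(C)C | intermediate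
15 | 11α-alcohol of 14 (equatorial hydroxyl, trans to the C9 side chain) | C=C[C@@]1(C)C[C@@H](O)[C@H]([C@@](C)(CCO[Si](C)(C)C(C)(C)C)C=C(C)C)C[C@H]1O[Si](C)(C)C(C)(C)C | intermediate
16 | 11α-benzoate of 15 | C=C[C@@]1(C)C[C@@H](OC(=O)c2ccccc2)[C@H]([C@@](C)(CCO[Si](C)(C)C(C)(C)C)C=C(C)C)C[C@H]1O[Si](C)(C)C(C)(C)C | intermediate
17 | diol: 16 with free 14α-hydroxyl and free primary C2 hydroxyl | C=C[C@@]1(C)C[C@@H](OC(=O)c2ccccc2)[C@H]([C@@](C)(CCO)C=C(C)C)C[C@H]1O | intermediate
18 | keto acid: C14 ketone and C2 carboxylic acid; 11α-benzoate; C10 carries methyl, CH2CO2H and 2-methylprop-1-enyl | C=C[C@@]1(C)C[C@@H](OC(=O)c2ccccc2)[C@H]([C@@](C)(CC(=O)O)C=C(C)C)CC1=O | intermediate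
19 | C8 hydroxy ketone of 18 (8α-hydroxyl expected) | C=C[C@@]1(C)C[C@@H](OC(=O)c2ccccc2)[C@H]([C@@](C)(CC(=O)O)C=C(C)C)[C@@H](O)C1=O | intermediate
20 | C8 triethylsilyl ether of 19 | C=C[C@@]1(C)C[C@@H](OC(=O)c2ccccc2)[C@H]([C@@](C)(CC(=O)O)C=C(C)C)[C@@H](O[Si](CC)(CC)CC)C1=O | intermediate
21 | aldol adduct: C8 quaternary with 8β-OSiEt3 and 8α-(1-hydroxyethyl) (both carbinol epimers) | C=C[C@@]1(C)C[C@@H](OC(=O)c2ccccc2)[C@H]([C@@](C)(CC(=O)O)C=C(C)C)[C@@](O[Si](CC)(CC)CC)(C(C)O)C1=O | intermediate
22 | methyl ketone: 8α-acetyl, 8β-OSiEt3 | C=C[C@@]1(C)C[C@@H](OC(=O)c2ccccc2)[C@H]([C@@](C)(CC(=O)O)C=C(C)C)[C@@](O[Si](CC)(CC)CC)(C(C)=O)C1=O | intermediate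
23 | iodo ketone: 8α-iodoacetyl, 8β-OSiEt3 | C=C[C@@]1(C)C[C@@H](OC(=O)c2ccccc2)[C@H]([C@@](C)(CC(=O)O)C=C(C)C)[C@@](O[Si](CC)(CC)CC)(C(=O)CI)C1=O | intermediate
24 | tricyclic keto diacid: trans-fused rings B/C, 5α-H, C7 ketone, 8β-OSiEt3, C2 and C3 carboxylic acids | C=C[C@@]1(C)C[C@@H](OC(=O)c2ccccc2)[C@@H]2[C@@](C)(CC(=O)O)[C@H](C(C)(C)C(=O)O)CC(=O)[C@@]2(O[Si](CC)(CC)CC)C1=O | intermediate
25 | 8β-hydroxy-7-keto diacid | C=C[C@@]1(C)C[C@@H](OC(=O)c2ccccc2)[C@@H]2[C@@](C)(CC(=O)O)[C@H](C(C)(C)C(=O)O)CC(=O)[C@@]2(O)C1=O | intermediate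
26 | 7α,8β-diol diacid | C=C[C@@]1(C)C[C@@H](OC(=O)c2ccccc2)[C@@H]2[C@@](C)(CC(=O)O)[C@H](C(C)(C)C(=O)O)C[C@@H](O)[C@@]2(O)C1=O | intermediate
27 | CNP0315860.1: 7α-acetoxy-11α-benzoyloxy-8β-hydroxy-14-oxo-2,3-seco-isopimar-15-ene-2,3-dioic acid | C=C[C@@]1(C)C[C@@H](OC(=O)c2ccccc2)[C@@H]2[C@@](C)(CC(=O)O)[C@H](C(C)(C)C(=O)O)C[C@@H](OC(C)=O)[C@@]2(O)C1=O | target

Total step count: 21. Longest linear sequence: 19 steps (steps 1–6 and 9–21, from compound 1); steps 7 and 8 build the allylic alcohol 12 in a side branch.

Steps most likely to fail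

Step 18 (key step). The tertiary C4 radical may be intercepted before it captures CO (iodine transfer followed by loss of hydrogen iodide, or hydrogen abstraction), the iodo ketone may be hydrolysed by the aqueous base before the chain starts, or the C6 radical may attack the C13 vinyl group. Fallback: ring closure and carbonylation are separated. Starting from 23, an iodine-atom-transfer radical cyclisation without CO (BEt3, air, C6H6, rt) should give the ring B closed tertiary iodide F1, which is isolated. In a second flask F1 is carbonylated on its own (CO 45 atm, hν, Pd(PPh3)4, K2CO3, H2O), a reaction known for tertiary alkyl iodides, and the route is rejoined at 24.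

Step 9. Exchange of the hindered tertiary allylic alcohol into the ketal may be slow, the acid may ionise or dehydrate that alcohol, facial or chair selectivity may erode, and C9 may epimerise under hot acid. Fallback: the allyl enol ether is made by cross-coupling instead of acid exchange. Starting from 8, hydrazine hydrate in ethanol gives the hydrazone F2, and iodine with tetramethylguanidine in ether (Barton vinyl iodide synthesis) gives the C9=C11 vinyl iodide F3. Copper-catalysed C–O coupling of F3 with alcohol 12 (CuI, 3,4,7,8-tetramethyl-1,10-phenanthroline, Cs2CO3, xylene, 120–140 °C) forms enol ether 13 under basic conditions, and 13 rearranges in the same flask; the route is rejoined at 14.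

Step 5. Methyl transfer may go 1,6 to the dienone, or facial selectivity may be poor. Fallback: the order of the two C13 substituents is reversed and the vinyl group is delivered by the oxygen. Starting from 5, MeMgBr then 1 M HCl gives (4R)-4-[(tert-butyldimethylsilyl)oxy]-3-methylcyclohex-2-en-1-one F4. Aqueous HF in MeCN gives (4R)-4-hydroxy-3-methylcyclohex-2-en-1-one F5. Alkoxide-directed syn 1,4-addition of CH2=CHMgBr (3 equiv, THF, −78 → 0 °C) should give (3R,4R)-3-ethenyl-4-hydroxy-3-methylcyclohexan-1-one F6 with vinyl cis to the hydroxyl. Silylation (t-BuMe2SiCl, imidazole) rejoins the route at 8.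

Further compounds
F1 | step 18 | tertiary iodide: tricyclic 7-keto acid with 8β-OSiEt3 and a 2-iodopropan-2-yl group on C5 (5α-H) | C=C[C@@]1(C)C[C@@H](OC(=O)c2ccccc2)[C@@H]2[C@@](C)(CC(=O)O)[C@H](C(C)(C)I)CC(=O)[C@@]2(O[Si](CC)(CC)CC)C1=O
F2 | step 9 | hydrazone of ketone 8 | C=C[C@@]1(C)CC(=NN)CC[C@H]1O[Si](C)(C)C(C)(C)C
F3 | step 9 | tert-butyl{[(1R,2R)-2-ethenyl-4-iodo-2-methylcyclohex-4-en-1-yl]oxy}dimethylsilane (C9=C11 vinyl iodide) | C=C[C@@]1(C)CC(I)=CC[C@H]1O[Si](C)(C)C(C)(C)C
F4 | step 5 | (4R)-4-[(tert-butyldimethylsilyl)oxy]-3-methylcyclohex-2-en-1-one | CC1=CC(=O)CC[C@H]1O[Si](C)(C)C(C)(C)C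
F5 | step 5 | (4R)-4-hydroxy-3-methylcyclohex-2-en-1-one | CC1=CC(=O)CC[C@H]1O
F6 | step 5 | (3R,4R)-3-ethenyl-4-hydroxy-3-methylcyclohexan-1-one | C=C[C@@]1(C)CC(=O)CC[C@H]1O
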